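**Retrosynthetic overview**
1. Target 15 ⇒ diene 13 by disconnecting the C13–O and C16–O bonds; an enantioselective 1,2-dioxygenation of the 2-substituted diene is the last step and sets C13.
2. Diene 13 ⇒ methyl ketone 11 (enol triflate, vinyl coupling).
3. Keto ester 11 ⇒ bicyclic diol 6 (C18 alcohol to methyl ester, C3–OH removed).
4. Diol 6 ⇒ epoxy polyene 3: rings A and B close in one radical cascade (ring A first, then ring B), ending as the 8(17)-exocyclic alkene.
5. Epoxy alcohol 3 ⇒ (5E,9E)-farnesylacetone 1 by ω-hydroxylation and asymmetric epoxidation; this C–O bond formation is the only source of absolute configuration for the decalin.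

Assumption: (5E,9E)-farnesylacetone is bought geometrically pure; positions are given in labdane numbering (C1–C20), the target being an ent-labdane with the C18 ester equatorial (anti to the C10 methyl).

**Step 1**
Reactants: 1 (5E,9E)-6,10,14-trimethylpentadeca-5,9,13-trien-2-one
Product: 2 (5E,9E,13E)-15-hydroxy-6,10,14-trimethylpentadeca-5,9,13-trien-2-one
Conditions: SeO2 (0.2 equiv), t-BuOOH (3 equiv), salicylic acid (0.1 equiv), CH2Cl2, 0 °C to rt
Reagents that add atoms: tert-butyl hydroperoxide CC(C)(C)OO; selenium dioxide O=[Se]=O (catalytic carrier of the oxygen atom)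
Why: Sharpless catalytic SeO2 allylic hydroxylation (ene reaction, then [2,3]-shift) attacks the terminal isopropylidene group in preference to the internal alkenes and gives the (E)-allylic alcohol; no stereocentre is formed.

**Step 2**
Reactants: 2 (5E,9E,13E)-15-hydroxy-6,10,14-trimethylpentadeca-5,9,13-trien-2-one
Product: 3 (5E,9E)-12-[(2R,3R)-3-(hydroxymethyl)-3-methyloxiran-2-yl]-6,10-dimethyldodeca-5,9-dien-2-one
Conditions: Ti(OiPr)4 (10 mol %), D-(−)-diethyl tartrate (12 mol %), t-BuOOH, 4 Å sieves, CH2Cl2, −20 °C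
Reagents that add atoms: tert-butyl hydroperoxide CC(C)(C)OO
Why: Sharpless asymmetric epoxidation touches only the allylic alcohol, and the D-(−)-tartrate gives the (2R,3R)-epoxide (C3 R), from which every ring stereocentre is later relayed.

**Step 3**
Reactants: 3 (5E,9E)-12-[(2R,3R)-3-(hydroxymethyl)-3-methyloxiran-2-yl]-6,10-dimethyldodeca-5,9-dien-2-one
Product: 6 4-[(1R,4aS,5S,6R,8aS)-6-hydroxy-5-(hydroxymethyl)-5,8a-dimethyl-2-methylidenedecahydronaphthalen-1-yl]butan-2-one, via epoxy silyl ether 4 (not isolated), via bis(trimethylsilyl) ether 5 (not isolated)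
Conditions: Cp2TiCl2 (20 mol %), Mn dust, TMSCl, 2,4,6-collidine, THF (0.02 M), rt; then 0.5 M HCl, THF
Reagents that add atoms: none
Why: Titanocene-catalysed radical epoxypolyene bicyclization (Cp2TiCl, trivalent titanium; Nugent–RajanBabu opening): after silylation of the free hydroxyl in the flask, the tertiary C4 radical closes 6-endo/6-endo through a chair–chair array with the C3 oxygen equatorial, which relays C3 (R) to C5, C10 (trans fusion) and C9 (equatorial chain), the planar C4 radical closes with the larger CH2O group equatorial (anti to the C10 methyl), and β-hydride elimination from the C8 titanium alkyl gives the exocyclic alkene.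

**Step 4**
Reactants: 6 4-[(1R,4aS,5S,6R,8aS)-6-hydroxy-5-(hydroxymethyl)-5,8a-dimethyl-2-methylidenedecahydronaphthalen-1-yl]butan-2-one
Product: 8 (1R,2R,4aS,5R,8aS)-2-hydroxy-1,4a-dimethyl-6-methylidene-5-(3-oxobutyl)decahydronaphthalene-1-carboxylic acid, via hydroxy aldehyde 7 (not isolated)
Conditions: TEMPO (10 mol %), PhI(OAc)2, CH2Cl2, rt; then NaClO2, NaH2PO4, 2-methylbut-2-ene, t-BuOH/H2O, 0 °C
Reagents that add atoms: sodium chlorite [Na+].[O-]Cl=O
Why: TEMPO/PhI(OAc)2 oxidation takes the primary neopentyl alcohol in preference to the hindered secondary one, and Pinnick oxidation with a chlorine scavenger spares the exocyclic alkene; C4 is quaternary and cannot epimerize.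

**Step 5**
Reactants: 8 (1R,2R,4aS,5R,8aS)-2-hydroxy-1,4a-dimethyl-6-methylidene-5-(3-oxobutyl)decahydronaphthalene-1-carboxylic acid
Product: 9 methyl (1R,2R,4aS,5R,8aS)-2-hydroxy-1,4a-dimethyl-6-methylidene-5-(3-oxobutyl)decahydronaphthalene-1-carboxylate
Conditions: TMSCHN2, MeOH/toluene, 0 °C
Reagents that add atoms: (trimethylsilyl)diazomethane C[Si](C)(C)C=[N+]=[N-]
Why: Diazoalkane esterification is neutral, so the β-hydroxy ester with its quaternary α-carbon never meets retro-aldol (basic) conditions.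

**Step 6**
Reactants: 9 methyl (1R,2R,4aS,5R,8aS)-2-hydroxy-1,4a-dimethyl-6-methylidene-5-(3-oxobutyl)decahydronaphthalene-1-carboxylate
Product: 10 methyl (1R,2R,4aS,5R,8aS)-2-(1H-imidazole-1-carbothioyloxy)-1,4a-dimethyl-6-methylidene-5-(3-oxobutyl)decahydronaphthalene-1-carboxylate
Conditions: 1,1'-thiocarbonyldiimidazole, DMAP (cat.), ClCH2CH2Cl, 70 °C
Reagents that add atoms: 1,1'-thiocarbonyldiimidazole S=C(n1ccnc1)n1ccnc1
Why: Thioacylation of the equatorial C3 alcohol gives the radical-labile thiocarbamate, the first half of a Barton–McCombie deoxygenation.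

**Step 7**
Reactants: 10 methyl (1R,2R,4aS,5R,8aS)-2-(1H-imidazole-1-carbothioyloxy)-1,4a-dimethyl-6-methylidene-5-(3-oxobutyl)decahydronaphthalene-1-carboxylate
Product: 11 methyl (1S,4aS,5R,8aS)-1,4a-dimethyl-6-methylidene-5-(3-oxobutyl)decahydronaphthalene-1-carboxylate
Conditions: Bu3SnH, AIBN (cat.), toluene, 100 °C
Reagents that add atoms: none
Why: Barton–McCombie radical deoxygenation removes the C3 oxygen (tin radical adds to C=S, the C3–O bond fragments, Bu3SnH reduces the secondary radical) and leaves C4, C5, C9 and C10 untouched.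

**Step 8**
Reactants: 11 methyl (1S,4aS,5R,8aS)-1,4a-dimethyl-6-methylidene-5-(3-oxobutyl)decahydronaphthalene-1-carboxylate
Product: 12 methyl (1S,4aS,5R,8aS)-1,4a-dimethyl-6-methylidene-5-[3-(trifluoromethylsulfonyloxy)but-3-en-1-yl]decahydronaphthalene-1-carboxylate
Conditions: LDA, THF, −78 °C; Comins' reagent, −78 °C; then 0.5 M HCl work-up
Reagents that add atoms: Comins' reagent, N-(5-chloropyridin-2-yl)-1,1,1-trifluoro-N-(trifluoromethylsulfonyl)methanesulfonamide O=S(=O)(N(c1ccc(Cl)cn1)S(=O)(=O)C(F)(F)F)C(F)(F)F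
Why: Kinetic enolization of the methyl ketone at the methyl group (the ester has no α-hydrogen) followed by O-triflation gives the terminal enol triflate.

**Step 9**
Reactants: 12 methyl (1S,4aS,5R,8aS)-1,4a-dimethyl-6-methylidene-5-[3-(trifluoromethylsulfonyloxy)but-3-en-1-yl]decahydronaphthalene-1-carboxylate
Product: 13 methyl (1S,4aS,5R,8aS)-1,4a-dimethyl-6-methylidene-5-(3-methylidenepent-4-en-1-yl)decahydronaphthalene-1-carboxylate
Conditions: tributyl(vinyl)stannane, Pd(PPh3)4 (5 mol %), LiCl, THF, 65 °C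
Reagents that add atoms: tributyl(vinyl)stannane C=C[Sn](CCCC)(CCCC)CCCC
Why: Stille coupling of the alkenyl triflate (LiCl-promoted) forms the C13–C14 bond and delivers the 2-substituted 1,3-diene.

**Step 10**
Reactants: 13 methyl (1S,4aS,5R,8aS)-1,4a-dimethyl-6-methylidene-5-(3-methylidenepent-4-en-1-yl)decahydronaphthalene-1-carboxylate
Product: 15 methyl (1S,4aS,5R,8aS)-5-[(3R)-3-hydroxy-3-(hydroxymethyl)pent-4-en-1-yl]-1,4a-dimethyl-6-methylidenedecahydronaphthalene-1-carboxylate, via diacetate 14 (not isolated)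
Conditions: 9-mesityl-10-methylacridinium tetrafluoroborate (5 mol %), Cu(MeCN)4PF6 (10 mol %), t-Bu-bisoxazoline (12 mol %) of the required handedness, AgOAc (2.2 equiv), AcOH, MeCN (0.02 M), 450 nm LED, −10 °C; then concentrate, K2CO3, MeOH, 0 °C
Reagents that add atoms: silver acetate [Ag+].CC(=O)[O-] (acetate pool shared with acetic acid CC(=O)O)
Why: Proposed new method: dual acridinium-photoredox/copper–bisoxazoline enantioselective 1,2-diacetoxylation of a 2-alkyl-1,3-diene — the excited acridinium oxidizes only the diene (about 1.9 V against about 2.5 V for the isolated exocyclic alkene), acetate adds to C16 of the radical cation because that leaves the more substituted allyl radical, the divalent copper acetate complex traps this radical and C–O reductive elimination from the trivalent allylcopper at the tertiary terminus forms the C13–O bond and sets C13 (R) under ligand control (the ligand antipode is fixed by a pilot run), AgOAc re-oxidizes monovalent copper and the acridine radical, and methanolysis frees the diol; the closest known reaction types are anti-Markovnikov hydroacetoxylation of alkene radical cations and copper-catalysed asymmetric carboesterification of dienes (Kharasch–Sosnovsky-type C–O bond formation).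

**Compound list**
1 | (5E,9E)-6,10,14-trimethylpentadeca-5,9,13-trien-2-one ((E,E)-farnesylacetone) | CC(=O)CC/C=C(\C)CC/C=C(\C)CCC=C(C)C | starting material
2 | (5E,9E,13E)-15-hydroxy-6,10,14-trimethylpentadeca-5,9,13-trien-2-one | CC(=O)CC/C=C(\C)CC/C=C(\C)CC/C=C(\C)CO | intermediate
3 | (5E,9E)-12-[(2R,3R)-3-(hydroxymethyl)-3-methyloxiran-2-yl]-6,10-dimethyldodeca-5,9-dien-2-one | CC(=O)CC/C=C(\C)CC/C=C(\C)CC[C@H]1O[C@]1(C)CO | intermediate
4 | (5E,9E)-6,10-dimethyl-12-[(2R,3R)-3-methyl-3-(trimethylsilyloxymethyl)oxiran-2-yl]dodeca-5,9-dien-2-one | CC(=O)CC/C=C(\C)CC/C=C(\C)CC[C@H]1O[C@]1(C)CO[Si](C)(C)C | intermediate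
5 | 4-[(1R,4aS,5S,6R,8aS)-5,8a-dimethyl-2-methylidene-6-(trimethylsilyloxy)-5-(trimethylsilyloxymethyl)decahydronaphthalen-1-yl]butan-2-one | CC(=O)CC[C@@H]1C(=C)CC[C@H]2[C@@]1(C)CC[C@@H](O[Si](C)(C)C)[C@]2(C)CO[Si](C)(C)C | intermediate
6 | 4-[(1R,4aS,5S,6R,8aS)-6-hydroxy-5-(hydroxymethyl)-5,8a-dimethyl-2-methylidenedecahydronaphthalen-1-yl]butan-2-one (3-OH and C18 CH2OH equatorial, trans-decalin) | CC(=O)CC[C@@H]1C(=C)CC[C@H]2[C@@]1(C)CC[C@@H](O)[C@]2(C)CO | intermediate
7 | (1R,2R,4aS,5R,8aS)-2-hydroxy-1,4a-dimethyl-6-methylidene-5-(3-oxobutyl)decahydronaphthalene-1-carbaldehyde | CC(=O)CC[C@@H]1C(=C)CC[C@H]2[C@@]1(C)CC[C@@H](O)[C@]2(C)C=O | intermediate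
8 | (1R,2R,4aS,5R,8aS)-2-hydroxy-1,4a-dimethyl-6-methylidene-5-(3-oxobutyl)decahydronaphthalene-1-carboxylic acid | CC(=O)CC[C@@H]1C(=C)CC[C@H]2[C@@]1(C)CC[C@@H](O)[C@]2(C)C(=O)O | intermediate
9 | methyl (1R,2R,4aS,5R,8aS)-2-hydroxy-1,4a-dimethyl-6-methylidene-5-(3-oxobutyl)decahydronaphthalene-1-carboxylate | CC(=O)CC[C@@H]1C(=C)CC[C@H]2[C@@]1(C)CC[C@@H](O)[C@]2(C)C(=O)OC | intermediate
10 | methyl (1R,2R,4aS,5R,8aS)-2-(1H-imidazole-1-carbothioyloxy)-1,4a-dimethyl-6-methylidene-5-(3-oxobutyl)decahydronaphthalene-1-carboxylate | CC(=O)CC[C@@H]1C(=C)CC[C@H]2[C@@]1(C)CC[C@@H](OC(=S)n3ccnc3)[C@]2(C)C(=O)OC | intermediate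
11 | methyl (1S,4aS,5R,8aS)-1,4a-dimethyl-6-methylidene-5-(3-oxobutyl)decahydronaphthalene-1-carboxylate | CC(=O)CC[C@@H]1C(=C)CC[C@H]2[C@@]1(C)CCC[C@]2(C)C(=O)OC | intermediate
12 | methyl (1S,4aS,5R,8aS)-1,4a-dimethyl-6-methylidene-5-[3-(trifluoromethylsulfonyloxy)but-3-en-1-yl]decahydronaphthalene-1-carboxylate | C=C(OS(=O)(=O)C(F)(F)F)CC[C@@H]1C(=C)CC[C@H]2[C@@]1(C)CCC[C@]2(C)C(=O)OC | intermediate
13 | methyl (1S,4aS,5R,8aS)-1,4a-dimethyl-6-methylidene-5-(3-methylidenepent-4-en-1-yl)decahydronaphthalene-1-carboxylate | C=CC(=C)CC[C@@H]1C(=C)CC[C@H]2[C@@]1(C)CCC[C@]2(C)C(=O)OC | intermediate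
14 | methyl (1S,4aS,5R,8aS)-5-[(3R)-3-acetoxy-3-(acetoxymethyl)pent-4-en-1-yl]-1,4a-dimethyl-6-methylidenedecahydronaphthalene-1-carboxylate | C=C[C@@](OC(C)=O)(COC(C)=O)CC[C@@H]1C(=C)CC[C@H]2[C@@]1(C)CCC[C@]2(C)C(=O)OC | intermediate
15 | methyl (1S,4aS,5R,8aS)-5-[(3R)-3-hydroxy-3-(hydroxymethyl)pent-4-en-1-yl]-1,4a-dimethyl-6-methylidenedecahydronaphthalene-1-carboxylate | C=C[C@@](O)(CO)CC[C@@H]1C(=C)CC[C@H]2[C@@]1(C)CCC[C@]2(C)C(=O)OC | target

**Totals**
Total steps: 10. Longest linear sequence: 10 (fully linear from 1).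

**Steps most likely to fail, with fallbacks**

Step 10 (the proposed new dioxygenation). Possible failures are acetate attack at C15 instead of C16, C–O formation at the primary allyl terminus (1,4-diacetate), low enantioselectivity at a centre flanked by two CH2 groups, and dimerization of the diene radical cation. The fallback uses only known chemistry, sets out from enol triflate 12 and returns at target 15. Stille coupling of 12 with (tributylstannyl)methanol (Pd(PPh3)4, LiCl, dioxane, 90 °C) gives the 2-substituted allylic alcohol F1. Sharpless asymmetric epoxidation (Ti(OiPr)4, L-(+)-diethyl tartrate, t-BuOOH, 4 Å sieves, CH2Cl2, −20 °C) ignores the exocyclic alkene and gives the (2S)-epoxy alcohol F2, so the C13–O bond is again formed under reagent control. Excess dimethylsulfonium methylide (Me3S+ I−, n-BuLi, THF, −10 °C to rt) opens the epoxide at its CH2 carbon and eliminates dimethyl sulfide, giving the vinyl carbinol 15 with C13 unchanged (R).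

Step 3 (titanocene bicyclization). The yield of such cascades is moderate. The specific danger here is the free ketone: the C8 radical can add to the titanium-activated carbonyl, and the C4 facial selectivity may also erode. The fallback masks the ketone, sets out from allylic alcohol 2 and returns at diol 6. Ketalization of 2 (ethylene glycol, PPTS, benzene, reflux) gives the dioxolane allylic alcohol F3. Epoxidation as in step 2 gives the (2R,3R)-epoxy alcohol ketal F4. The same titanocene conditions then give the bicyclic diol ketal F5, and PPTS in aqueous acetone releases 6.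

Step 4 (oxidation of the neopentyl alcohol next to a free β-hydroxyl). The intermediate β-hydroxy aldehyde has a quaternary α-carbon and can undergo retro-aldol ring opening, and the hindered aldehyde may stall. The fallback removes the C3 oxygen first, sets out from diol 6 and returns at keto ester 11. Thiocarbonyldiimidazole (toluene, 80 °C) converts the 1,3-diol into the six-membered cyclic thionocarbonate F6. Bu3SnH/AIBN (toluene, 110 °C) cleaves it at the secondary C3–O bond, and K2CO3/MeOH work-up gives the 3-deoxy primary alcohol F7. Jones oxidation (CrO3, H2SO4, acetone, 0 °C) gives the carboxylic acid F8, and TMSCHN2 gives 11.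

**Further compounds**
F1 | step 10 | methyl (1S,4aS,5R,8aS)-5-[3-(hydroxymethyl)but-3-en-1-yl]-1,4a-dimethyl-6-methylidenedecahydronaphthalene-1-carboxylate | C=C(CO)CC[C@@H]1C(=C)CC[C@H]2[C@@]1(C)CCC[C@]2(C)C(=O)OC
F2 | step 10 | methyl (1S,4aS,5R,8aS)-5-{2-[(2S)-2-(hydroxymethyl)oxiran-2-yl]ethyl}-1,4a-dimethyl-6-methylidenedecahydronaphthalene-1-carboxylate | C1O[C@]1(CO)CC[C@@H]2C(=C)CC[C@H]3[C@@]2(C)CCC[C@]3(C)C(=O)OC
F3 | step 3 | (2E,6E,10E)-2,6,10-trimethyl-13-(2-methyl-1,3-dioxolan-2-yl)trideca-2,6,10-trien-1-ol | CC1(CC/C=C(\C)CC/C=C(\C)CC/C=C(\C)CO)OCCO1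
F4 | step 3 | {(2R,3R)-3-[(3E,7E)-3,7-dimethyl-10-(2-methyl-1,3-dioxolan-2-yl)deca-3,7-dien-1-yl]-2-methyloxiran-2-yl}methanol | CC1(CC/C=C(\C)CC/C=C(\C)CC[C@H]2O[C@]2(C)CO)OCCO1
F5 | step 3 | (1S,2R,4aS,5R,8aS)-1-(hydroxymethyl)-1,4a-dimethyl-6-methylidene-5-[2-(2-methyl-1,3-dioxolan-2-yl)ethyl]decahydronaphthalen-2-ol | CC1(CC[C@@H]2C(=C)CC[C@H]3[C@@]2(C)CC[C@@H](O)[C@]3(C)CO)OCCO1
F6 | step 4 | cyclic thionocarbonate (1,3-dioxane-2-thione bridging O3 and O18) of diol 6 | CC(=O)CC[C@@H]1C(=C)CC[C@H]2[C@@]1(C)CC[C@H]3OC(=S)OC[C@]23C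
F7 | step 4 | 4-[(1R,4aS,5S,8aS)-5-(hydroxymethyl)-5,8a-dimethyl-2-methylidenedecahydronaphthalen-1-yl]butan-2-one | CC(=O)CC[C@@H]1C(=C)CC[C@H]2[C@@]1(C)CCC[C@]2(C)CO
F8 | step 4 | (1S,4aS,5R,8aS)-1,4a-dimethyl-6-methylidene-5-(3-oxobutyl)decahydronaphthalene-1-carboxylic acid | CC(=O)CC[C@@H]1C(=C)CC[C@H]2[C@@]1(C)CCC[C@]2(C)C(=O)O
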